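**Strategy.** The route rests on cutting the trisubstituted C(CH3)=CH olefin (C8=C9, daucane numbering) of the seven-membered ring. Ring-closing olefin metathesis joins a methallyl arm on C6 to a vinyl carbinol on C10 and so closes the cycloheptene in one operation. It exploits the cis fusion at C1/C5, which holds both arms on one face of the cyclopentane. The precursor, diene 13, carries all five stereocentres and comes from a chiral-pool butenolide by trans conjugate addition, double α-alkylation, a first metathesis to the cyclopentene, convex-face hydration and reagent-controlled ketone reduction.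

Key step: step 11

Atom labels (daucane numbering, used throughout): C1 (quaternary C–CH3), C2, C3, C4 (C(OH)–isopropyl), C5 (ring-fusion CH), C6 (CH–O–anisoyl), C7 (CH2), C8 (=C–CH3), C9 (=CH), C10 (CH–OAc). The five-membered ring is C1–C5; the seven-membered ring is C1, C5–C10.

Remark: butenolide 1 is taken as the purchasable (R)-enantiomer of the familiar hydroxymethyl butenolide synthon; the other inputs (2-bromo-3-methylbut-1-ene, allyl bromide, isopropenyl- and vinylmagnesium bromide, 4-methoxybenzoyl chloride) are catalogue reagents.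

Step 1
Reactants: 1 (R)-5-(hydroxymethyl)furan-2(5H)-one
Product: 2 (R)-5-{[(tert-butyldiphenylsilyl)oxy]methyl}furan-2(5H)-one
Conditions: TBDPSCl, imidazole, DMF, 0 °C to rt
Reagents that add atoms: tert-butyl(chloro)diphenylsilane, CC(C)(C)[Si](Cl)(c1ccccc1)c1ccccc1
Why: Standard silylation of the primary alcohol installs a bulky ether on C7 that shields one face of the butenolide in the next step, the C6 stereocentre being untouched.

Step 2
Reactants: 2 (R)-5-{[(tert-butyldiphenylsilyl)oxy]methyl}furan-2(5H)-one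
Product: 4 (3R,4S,5R)-5-{[(tert-butyldiphenylsilyl)oxy]methyl}-4-(3-methylbut-1-en-2-yl)-3-(prop-2-en-1-yl)dihydrofuran-2(3H)-one, via bromomagnesium lactone enolate 3 (not isolated)
Conditions: (3-methylbut-1-en-2-yl)magnesium bromide (from 2-bromo-3-methylbut-1-ene and Mg, THF), CuBr·SMe2 (10 mol%), THF, −78 °C; then allyl bromide, HMPA, −78 to −20 °C
Reagents that add atoms: 2-bromo-3-methylbut-1-ene (used as its Grignard reagent), CC(C)C(Br)=C; allyl bromide, C=CCBr
Why: Copper-catalysed conjugate addition of the alkenyl Grignard reagent should occur anti to the C6 silyloxymethyl group and set C5, and the enolate is then allylated anti to the new C5 substituent (three-component conjugate addition–enolate alkylation), which sets a provisional C1 centre.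

Step 3
Reactants: 4 (3R,4S,5R)-5-{[(tert-butyldiphenylsilyl)oxy]methyl}-4-(3-methylbut-1-en-2-yl)-3-(prop-2-en-1-yl)dihydrofuran-2(3H)-one
Product: 5 (3S,4R,5R)-5-{[(tert-butyldiphenylsilyl)oxy]methyl}-3-methyl-4-(3-methylbut-1-en-2-yl)-3-(prop-2-en-1-yl)dihydrofuran-2(3H)-one
Conditions: LDA, THF, −78 °C; then MeI, −78 to −40 °C
Reagents that add atoms: iodomethane, CI
Why: Diastereoselective lactone enolate alkylation, in which MeI attacks the planar enolate anti to the C5 alkenyl group, should create the quaternary C1 centre with CH3 trans and the allyl arm cis to the C5 substituent.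

Step 4
Reactants: 5 (3S,4R,5R)-5-{[(tert-butyldiphenylsilyl)oxy]methyl}-3-methyl-4-(3-methylbut-1-en-2-yl)-3-(prop-2-en-1-yl)dihydrofuran-2(3H)-one
Product: 6 (3R,3aR,6aS)-3-{[(tert-butyldiphenylsilyl)oxy]methyl}-6a-methyl-4-(propan-2-yl)-3,3a,6,6a-tetrahydro-1H-cyclopenta[c]furan-1-one
Conditions: second-generation Hoveyda–Grubbs catalyst (5 mol%), toluene, 80 °C
Reagents that add atoms: none
Why: Ring-closing metathesis of the cis-disposed allyl and 1-isopropylvinyl arms can only give the cis-fused cyclopentene, whose trisubstituted C3=C4 olefin already carries the isopropyl group, and no stereocentre changes.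

Step 5
Reactants: 6 (3R,3aR,6aS)-3-{[(tert-butyldiphenylsilyl)oxy]methyl}-6a-methyl-4-(propan-2-yl)-3,3a,6,6a-tetrahydro-1H-cyclopenta[c]furan-1-one
Product: 7 (3R,3aR,4R,6aS)-3-{[(tert-butyldiphenylsilyl)oxy]methyl}-4-hydroxy-6a-methyl-4-(propan-2-yl)hexahydro-1H-cyclopenta[c]furan-1-one
Conditions: Mn(dpm)3 (10 mol%), PhSiH3, O2 (1 atm), i-PrOH/CH2Cl2, 0 °C to rt
Reagents that add atoms: dioxygen, O=O
Why: Mukaiyama hydration by hydrogen-atom transfer places H on C3 and a tertiary radical on C4, which should capture O2 on the convex face of the cis-fused bicycle (anti to the lactone ring), so that the Markovnikov C4–OH is cis to H5 and to the C1 methyl group.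

Step 6
Reactants: 7 (3R,3aR,4R,6aS)-3-{[(tert-butyldiphenylsilyl)oxy]methyl}-4-hydroxy-6a-methyl-4-(propan-2-yl)hexahydro-1H-cyclopenta[c]furan-1-one
Product: 8 (3R,3aR,4R,6aS)-4-hydroxy-3-(hydroxymethyl)-6a-methyl-4-(propan-2-yl)hexahydro-1H-cyclopenta[c]furan-1-one
Conditions: TBAF, AcOH, THF, 0 °C to rt
Reagents that add atoms: none
Why: Fluoride-mediated desilylation frees the primary alcohol, and the acetic acid buffer keeps the resulting alkoxide from attacking the lactone.

Step 7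
Reactants: 8 (3R,3aR,4R,6aS)-4-hydroxy-3-(hydroxymethyl)-6a-methyl-4-(propan-2-yl)hexahydro-1H-cyclopenta[c]furan-1-one
Product: 10 (3S,3aR,4R,6aS)-4-hydroxy-6a-methyl-3-(2-methylprop-2-en-1-yl)-4-(propan-2-yl)hexahydro-1H-cyclopenta[c]furan-1-one, via primary triflate 9 (not isolated)
Conditions: Tf2O, 2,6-lutidine, CH2Cl2, −78 °C; then isopropenylmagnesium bromide, CuBr·SMe2 (10 mol%), THF, −78 to −30 °C
Reagents that add atoms: trifluoromethanesulfonic anhydride (its atoms stay only in 9), O=S(=O)(OS(=O)(=O)C(F)(F)F)C(F)(F)F; isopropenylmagnesium bromide, CC(=C)[Mg]Br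
Why: The primary hydroxyl is triflated selectively over the hindered tertiary one, and copper-catalysed Grignard displacement of the triflate at C7 (sp3–sp2 cross-coupling) should outrun attack on the hindered lactone, installing the methallyl arm without touching C6.

Step 8
Reactants: 10 (3S,3aR,4R,6aS)-4-hydroxy-6a-methyl-3-(2-methylprop-2-en-1-yl)-4-(propan-2-yl)hexahydro-1H-cyclopenta[c]furan-1-one
Product: 11 1-[(1S,2R,3R)-3-hydroxy-2-[(1S)-1-hydroxy-3-methylbut-3-en-1-yl]-1-methyl-3-(propan-2-yl)cyclopentyl]prop-2-en-1-one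
Conditions: vinylmagnesium bromide (3 equiv), THF, −78 to −40 °C; aq. NH4Cl
Reagents that add atoms: vinylmagnesium bromide, C=C[Mg]Br
Why: Acyl substitution of the lactone by one equivalent of the vinyl Grignard reagent at the hindered, α-quaternary carbonyl should stop at the tetrahedral alkoxide until the quench, so that ring opening delivers the C10 vinyl ketone and frees the C6 hydroxyl without creating a stereocentre.

Step 9
Reactants: 11 1-[(1S,2R,3R)-3-hydroxy-2-[(1S)-1-hydroxy-3-methylbut-3-en-1-yl]-1-methyl-3-(propan-2-yl)cyclopentyl]prop-2-en-1-one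
Product: 12 (1S)-1-[(1R,2S,5R)-5-hydroxy-2-methyl-2-(prop-2-enoyl)-5-(propan-2-yl)cyclopentyl]-3-methylbut-3-en-1-yl 4-methoxybenzoate
Conditions: 4-methoxybenzoyl chloride, pyridine, DMAP (10 mol%), CH2Cl2, 0 °C
Reagents that add atoms: 4-methoxybenzoyl chloride, COc1ccc(cc1)C(Cl)=O
Why: DMAP-catalysed esterification should take place only at the secondary C6 hydroxyl, because the tertiary C4 hydroxyl flanked by isopropyl is too hindered.

Step 10
Reactants: 12 (1S)-1-[(1R,2S,5R)-5-hydroxy-2-methyl-2-(prop-2-enoyl)-5-(propan-2-yl)cyclopentyl]-3-methylbut-3-en-1-yl 4-methoxybenzoate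
Product: 13 (1S)-1-[(1R,2S,5R)-5-hydroxy-2-[(1S)-1-hydroxyprop-2-en-1-yl]-2-methyl-5-(propan-2-yl)cyclopentyl]-3-methylbut-3-en-1-yl 4-methoxybenzoate
Conditions: (R)-Me-CBS oxazaborolidine ((R)-1-methyl-3,3-diphenyltetrahydro-1H,3H-pyrrolo[1,2-c][1,3,2]oxazaborole, 0.5 equiv), catecholborane, toluene, −78 °C
Reagents that add atoms: none
Why: In this Corey–Bakshi–Shibata reduction the ketone should bind the (R)-oxazaborolidine with the quaternary C1 group as the large and vinyl as the small flank, so that hydride is delivered to the face giving the (S)-carbinol at C10, while catecholborane at low temperature spares the olefins and the ester.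

Step 11
Reactants: 13 (1S)-1-[(1R,2S,5R)-5-hydroxy-2-[(1S)-1-hydroxyprop-2-en-1-yl]-2-methyl-5-(propan-2-yl)cyclopentyl]-3-methylbut-3-en-1-yl 4-methoxybenzoate
Product: 14 (3R,3aR,4S,8S,8aS)-3,8-dihydroxy-6,8a-dimethyl-3-(propan-2-yl)-1,2,3,3a,4,5,8,8a-octahydroazulen-4-yl 4-methoxybenzoate
Conditions: second-generation Hoveyda–Grubbs catalyst (10 mol%), toluene (5 mM), 80 °C, argon sparge
Reagents that add atoms: none
Why: Alkylidene exchange at the monosubstituted vinyl carbinol, helped by the free allylic hydroxyl, gives a ruthenium carbene at C9 that undergoes [2+2] cycloaddition with the 1,1-disubstituted C8 olefin and cycloreversion, releasing ethene and forming the C8=C9 double bond (Chauvin mechanism). The closest known reaction type is ring-closing metathesis of a 1,8-diene to a trisubstituted cycloheptene with a second-generation ruthenium catalyst. The seven-membered ring closes by olefin–olefin union of the C6 methallyl and C10 vinyl arms on a cis-1,2-disubstituted cyclopentane, giving the cis-fused hydroazulene. No stereocentre is created, and the ring enforces the Z geometry of the new olefin. The step needs cyclisation to outrun oligomerisation and allylic alcohol isomerisation, which is secured by the cis relationship of the two arms set in steps 2 to 4, by high dilution and by the absence of any other olefin in 13.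

Step 12
Reactants: 14 (3R,3aR,4S,8S,8aS)-3,8-dihydroxy-6,8a-dimethyl-3-(propan-2-yl)-1,2,3,3a,4,5,8,8a-octahydroazulen-4-yl 4-methoxybenzoate
Product: 15 (3R,3aR,4S,8S,8aS)-8-(acetyloxy)-3-hydroxy-6,8a-dimethyl-3-(propan-2-yl)-1,2,3,3a,4,5,8,8a-octahydroazulen-4-yl 4-methoxybenzoate
Conditions: Ac2O, pyridine, DMAP (5 mol%), CH2Cl2, 0 °C to rt
Reagents that add atoms: acetic anhydride, CC(=O)OC(C)=O
Why: Acetylation should occur at the secondary allylic C10 hydroxyl only, the tertiary C4 hydroxyl being too hindered, which completes the target.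

**Compound list**

1 | (R)-5-(hydroxymethyl)furan-2(5H)-one | O=C1C=C[C@H](CO)O1 | starting material
2 | (R)-5-{[(tert-butyldiphenylsilyl)oxy]methyl}furan-2(5H)-one | O=C1C=C[C@H](CO[Si](c2ccccc2)(c2ccccc2)C(C)(C)C)O1 | intermediate
3 | bromomagnesium enolate of (4S,5R)-5-{[(tert-butyldiphenylsilyl)oxy]methyl}-4-(3-methylbut-1-en-2-yl)dihydrofuran-2(3H)-one (bromomagnesium lactone enolate) | Br[Mg]OC1=C[C@@H](C(=C)C(C)C)[C@H](CO[Si](c2ccccc2)(c2ccccc2)C(C)(C)C)O1 | intermediate
4 | (3R,4S,5R)-5-{[(tert-butyldiphenylsilyl)oxy]methyl}-4-(3-methylbut-1-en-2-yl)-3-(prop-2-en-1-yl)dihydrofuran-2(3H)-one | O=C1[C@H](CC=C)[C@@H](C(=C)C(C)C)[C@H](CO[Si](c2ccccc2)(c2ccccc2)C(C)(C)C)O1 | intermediate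
5 | (3S,4R,5R)-5-{[(tert-butyldiphenylsilyl)oxy]methyl}-3-methyl-4-(3-methylbut-1-en-2-yl)-3-(prop-2-en-1-yl)dihydrofuran-2(3H)-one | O=C1[C@@](C)(CC=C)[C@@H](C(=C)C(C)C)[C@H](CO[Si](c2ccccc2)(c2ccccc2)C(C)(C)C)O1 | intermediate
6 | (3R,3aR,6aS)-3-{[(tert-butyldiphenylsilyl)oxy]methyl}-6a-methyl-4-(propan-2-yl)-3,3a,6,6a-tetrahydro-1H-cyclopenta[c]furan-1-one | O=C1O[C@@H](CO[Si](c3ccccc3)(c3ccccc3)C(C)(C)C)[C@@H]2C(C(C)C)=CC[C@]12C | intermediate
7 | (3R,3aR,4R,6aS)-3-{[(tert-butyldiphenylsilyl)oxy]methyl}-4-hydroxy-6a-methyl-4-(propan-2-yl)hexahydro-1H-cyclopenta[c]furan-1-one | O=C1O[C@@H](CO[Si](c3ccccc3)(c3ccccc3)C(C)(C)C)[C@@H]2[C@](O)(C(C)C)CC[C@]12C | intermediate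
8 | (3R,3aR,4R,6aS)-4-hydroxy-3-(hydroxymethyl)-6a-methyl-4-(propan-2-yl)hexahydro-1H-cyclopenta[c]furan-1-one | O=C1O[C@@H](CO)[C@@H]2[C@](O)(C(C)C)CC[C@]12C | intermediate
9 | [(3R,3aR,4R,6aS)-4-hydroxy-6a-methyl-1-oxo-4-(propan-2-yl)hexahydro-1H-cyclopenta[c]furan-3-yl]methyl trifluoromethanesulfonate (primary triflate) | O=C1O[C@@H](COS(=O)(=O)C(F)(F)F)[C@@H]2[C@](O)(C(C)C)CC[C@]12C | intermediate
10 | (3S,3aR,4R,6aS)-4-hydroxy-6a-methyl-3-(2-methylprop-2-en-1-yl)-4-(propan-2-yl)hexahydro-1H-cyclopenta[c]furan-1-one | O=C1O[C@@H](CC(C)=C)[C@@H]2[C@](O)(C(C)C)CC[C@]12C | intermediate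
11 | 1-[(1S,2R,3R)-3-hydroxy-2-[(1S)-1-hydroxy-3-methylbut-3-en-1-yl]-1-methyl-3-(propan-2-yl)cyclopentyl]prop-2-en-1-one | C=CC(=O)[C@@]1(C)CC[C@@](O)(C(C)C)[C@H]1[C@@H](O)CC(C)=C | intermediate
12 | (1S)-1-[(1R,2S,5R)-5-hydroxy-2-methyl-2-(prop-2-enoyl)-5-(propan-2-yl)cyclopentyl]-3-methylbut-3-en-1-yl 4-methoxybenzoate | C=CC(=O)[C@@]1(C)CC[C@@](O)(C(C)C)[C@H]1[C@@H](OC(=O)c2ccc(OC)cc2)CC(C)=C | intermediate
13 | (1S)-1-[(1R,2S,5R)-5-hydroxy-2-[(1S)-1-hydroxyprop-2-en-1-yl]-2-methyl-5-(propan-2-yl)cyclopentyl]-3-methylbut-3-en-1-yl 4-methoxybenzoate | C=C[C@H](O)[C@@]1(C)CC[C@@](O)(C(C)C)[C@H]1[C@@H](OC(=O)c2ccc(OC)cc2)CC(C)=C | intermediate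
14 | (3R,3aR,4S,8S,8aS)-3,8-dihydroxy-6,8a-dimethyl-3-(propan-2-yl)-1,2,3,3a,4,5,8,8a-octahydroazulen-4-yl 4-methoxybenzoate | COc1ccc(C(=O)O[C@H]2CC(C)=C[C@H](O)[C@@]3(C)CC[C@@](O)(C(C)C)[C@@H]23)cc1 | intermediate
15 | (3R,3aR,4S,8S,8aS)-8-(acetyloxy)-3-hydroxy-6,8a-dimethyl-3-(propan-2-yl)-1,2,3,3a,4,5,8,8a-octahydroazulen-4-yl 4-methoxybenzoate | COc1ccc(C(=O)O[C@H]2CC(C)=C[C@H](OC(C)=O)[C@@]3(C)CC[C@@](O)(C(C)C)[C@@H]23)cc1 | target

**Totals.** Total step count: 12. Longest linear sequence: 12 steps (from 1).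

**Steps most likely to fail**

1. Step 10. The oxazaborolidine may fail to override the bias of the neighbouring quaternary C1 centre (a Felkin–Anh analysis suggests that bias opposes the catalyst), or may discriminate poorly between the vinyl and tertiary-alkyl flanks, so that facial selectivity at C10 erodes. The fallback leaves the route at 10 and returns at 13. Lithium (trimethylsilyl)acetylide (THF, −78 °C) adds once to lactone 10 to give the silyl ynone F1. Acylation with 4-methoxybenzoyl chloride and pyridine gives the ynone ester F2. Noyori transfer hydrogenation with RuCl[(R,R)-TsDPEN](p-cymene) in i-PrOH, in which the alkyne takes the aryl role, should set C10 under catalyst control and give the propargylic alcohol F3. TBAF/AcOH removes silicon to give the terminal alkyne F4, and semi-hydrogenation (H2, Pd/CaCO3 poisoned with lead, quinoline) gives 13.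

2. Step 5. Oxygen capture by the planar C4 radical may be poorly face-selective, or hydrogen-atom transfer to the hindered isopropyl-substituted olefin may stall. The fallback leaves at 6 and returns at 7. mCPBA (CH2Cl2, NaHCO3, 0 °C) epoxidises the cyclopentene on its convex face to give the epoxy lactone F5. LiAlH4 (THF, 0 °C) opens the epoxide by hydride attack at C3 and reduces the lactone, giving the silyl ether triol F6. TEMPO/PhI(OAc)2 then oxidises the primary alcohol and re-closes the lactone to 7.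

3. Step 8. The tetrahedral intermediate may collapse before the quench, which would allow a second 1,2-addition or conjugate addition to the vinyl ketone. The fallback leaves at 10 and returns at 11. DIBAL-H (CH2Cl2, −78 °C) reduces the lactone to the lactol F7. Excess vinylmagnesium bromide opens it to the triol F8 (both C10 epimers, which converge). MnO2 then oxidises only the allylic alcohol to give 11.

**Further compounds**

F1 | step 10 | 1-[(1S,2R,3R)-3-hydroxy-2-[(1S)-1-hydroxy-3-methylbut-3-en-1-yl]-1-methyl-3-(propan-2-yl)cyclopentyl]-3-(trimethylsilyl)prop-2-yn-1-one | C[Si](C)(C)C#CC(=O)[C@@]1(C)CC[C@@](O)(C(C)C)[C@H]1[C@@H](O)CC(C)=C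
F2 | step 10 | (1S)-1-[(1R,2S,5R)-5-hydroxy-2-methyl-5-(propan-2-yl)-2-[3-(trimethylsilyl)prop-2-ynoyl]cyclopentyl]-3-methylbut-3-en-1-yl 4-methoxybenzoate | C[Si](C)(C)C#CC(=O)[C@@]1(C)CC[C@@](O)(C(C)C)[C@H]1[C@@H](OC(=O)c2ccc(OC)cc2)CC(C)=C
F3 | step 10 | (1S)-1-[(1R,2S,5R)-5-hydroxy-2-[(1R)-1-hydroxy-3-(trimethylsilyl)prop-2-yn-1-yl]-2-methyl-5-(propan-2-yl)cyclopentyl]-3-methylbut-3-en-1-yl 4-methoxybenzoate | C[Si](C)(C)C#C[C@H](O)[C@@]1(C)CC[C@@](O)(C(C)C)[C@H]1[C@@H](OC(=O)c2ccc(OC)cc2)CC(C)=C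
F4 | step 10 | (1S)-1-[(1R,2S,5R)-5-hydroxy-2-[(1S)-1-hydroxyprop-2-yn-1-yl]-2-methyl-5-(propan-2-yl)cyclopentyl]-3-methylbut-3-en-1-yl 4-methoxybenzoate | C#C[C@H](O)[C@@]1(C)CC[C@@](O)(C(C)C)[C@H]1[C@@H](OC(=O)c2ccc(OC)cc2)CC(C)=C
F5 | step 5 | (3R,3aR,4R,5S,6aS)-3-{[(tert-butyldiphenylsilyl)oxy]methyl}-4,5-epoxy-6a-methyl-4-(propan-2-yl)hexahydro-1H-cyclopenta[c]furan-1-one | O=C1O[C@@H](CO[Si](c4ccccc4)(c4ccccc4)C(C)(C)C)[C@@H]2[C@@]3(C(C)C)O[C@H]3C[C@]12C
F6 | step 5 | (1R)-2-[(tert-butyldiphenylsilyl)oxy]-1-[(1R,2S,5R)-5-hydroxy-2-(hydroxymethyl)-2-methyl-5-(propan-2-yl)cyclopentyl]ethan-1-ol | OC[C@@]1(C)CC[C@@](O)(C(C)C)[C@H]1[C@@H](O)CO[Si](c2ccccc2)(c2ccccc2)C(C)(C)C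
F7 | step 8 | (3S,3aR,4R,6aS)-6a-methyl-3-(2-methylprop-2-en-1-yl)-4-(propan-2-yl)hexahydro-1H-cyclopenta[c]furan-1,4-diol (both C1 epimers) | OC1O[C@@H](CC(C)=C)[C@@H]2[C@](O)(C(C)C)CC[C@]12C
F8 | step 8 | (1S)-1-[(1R,2S,5R)-5-hydroxy-2-(1-hydroxyprop-2-en-1-yl)-2-methyl-5-(propan-2-yl)cyclopentyl]-3-methylbut-3-en-1-ol (both epimers at the allylic carbinol) | C=CC(O)[C@@]1(C)CC[C@@](O)(C(C)C)[C@H]1[C@@H](O)CC(C)=C
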